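**Retrosynthetic overview**
1. Target 28 ⇐ diol 26 (acylation of the secondary C2–OH only) ⇐ 2-ketone 25/24 (dissolving-metal reduction sets C2) ⇐ 2-oxo-Δ3 enone 22 (conjugate methylation completes the C4 gem-dimethyl group).
2. Enone 22 ⇐ allylic boronate 20, the product of a thermal intramolecular Diels–Alder reaction of the acyclic tetraenyl boronate 19; bonds C1–C2 and C5–C10 form together, and no ring exists before this step.
3. Enabling feature: ring A (C1–C2–C3–C4–C5–C10), with one C4 methyl taken away, is the [4+2] adduct of a C2=C3–C4(Me)=C5 diene and the isopropenyl edge C10(C20)=C1. The remaining four atoms of ring B (C6–C7=C8–C9, Z-alkene) are exactly the tether, and C9 next to the dienophile steers the facial sense.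
4. 19 ⇐ three pieces: (S)-linalool (all ten carbons: C13 carbinol, C11–C16, C9, C10, C20, C1; SeO2 oxidation, phosphate, copper-catalysed SN2' alkenylation sets C9); (Z)-3-iodobut-2-en-1-ol (C6–C8, C17); (trimethylsilyl)butadiyne plus Me3Al (C2–C5, C18).
5. Ring order: rings A and B close simultaneously in step 14; the second C4 methyl (C19), the C2 carbinol and the ester follow.

Key step: step 14

Remark: labdane numbering is used (C10 angular carbon with methyl C20, C4 gem-dimethyl carbon, C2 ester carbinol, C9 bearing side chain C11–C16, C17 methyl on C8); the target is (2R,5R,9R,10R,13S), and (S)-(+)-linalool of high enantiomeric purity is taken as commercial.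

**Route**

Step 1
Reactants: 1 (S)-(+)-linalool [(3S)-3,7-dimethylocta-1,6-dien-3-ol]
Product: 2 (S)-linalool tert-butyldimethylsilyl ether
Conditions: TBSOTf, 2,6-lutidine, CH2Cl2, 0 °C to rt
Reagents that add atoms: tert-butyldimethylsilyl trifluoromethanesulfonate, CC(C)(C)[Si](C)(C)OS(=O)(=O)C(F)(F)F
Why: Silyl ether protection of the tertiary allylic alcohol with a silyl triflate, needed for the organometallic steps and the hot cycloaddition.

Step 2
Reactants: 2 (S)-linalool tert-butyldimethylsilyl ether
Product: 3 (2E,6S)-6-(tert-butyldimethylsilyloxy)-2,6-dimethylocta-2,7-dien-1-ol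
Conditions: SeO2 (0.3 equiv), t-BuOOH (2 equiv), salicylic acid (cat.), CH2Cl2, 0 °C to rt
Reagents that add atoms: selenium dioxide (oxygen donor, turned over by the peroxide), O=[Se]=O; tert-butyl hydroperoxide, CC(C)(C)OO
Why: Selenium dioxide allylic oxidation (ene reaction, then 2,3-sigmatropic shift) should hydroxylate the (E)-methyl of the trisubstituted alkene, the vinyl group having no allylic hydrogen.

Step 3
Reactants: 3 (2E,6S)-6-(tert-butyldimethylsilyloxy)-2,6-dimethylocta-2,7-dien-1-ol
Product: 4 diethyl (2E,6S)-6-(tert-butyldimethylsilyloxy)-2,6-dimethylocta-2,7-dien-1-yl phosphate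
Conditions: ClP(O)(OEt)2, pyridine, DMAP (cat.), CH2Cl2, 0 °C
Reagents that add atoms: diethyl chlorophosphate, CCOP(=O)(Cl)OCC
Why: O-Phosphorylation of the primary allylic alcohol gives the leaving group for the allylic substitution.

Step 4
Reactants: 5 but-2-yn-1-ol
Product: 7 (Z)-3-iodobut-2-en-1-ol, via sodium alkenylaluminate 6 (not isolated)
Conditions: NaAlH2(OCH2CH2OMe)2, THF, 0 °C to rt; then I2, THF, −78 °C
Reagents that add atoms: iodine, II
Why: Hydroxyl-directed trans-hydroalumination of the propargylic alcohol places aluminium on C3 cis to the CH2O group in a five-membered aluminate, and iodinolysis with retention should give the (Z)-iodoalkene.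

Step 5
Reactants: 7 (Z)-3-iodobut-2-en-1-ol
Product: 8 (Z)-triethyl[(3-iodobut-2-en-1-yl)oxy]silane
Conditions: TESCl, imidazole, CH2Cl2, 0 °C
Reagents that add atoms: chlorotriethylsilane, CC[Si](Cl)(CC)CC
Why: Silyl ether protection with a group that can later be removed beside the tertiary TBS ether.

Step 6
Reactants: 8 (Z)-triethyl[(3-iodobut-2-en-1-yl)oxy]silane
Product: 9 triethyl{[3-(4,4,5,5-tetramethyl-1,3,2-dioxaborolan-2-yl)but-2-en-1-yl]oxy}silane (boron cis to the CH2OTES group)
Conditions: B2pin2, PdCl2(PPh3)2 (3 mol%), PPh3 (6 mol%), KOPh, toluene, 50 °C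
Reagents that add atoms: bis(pinacolato)diboron, CC1(C)OB(OC1(C)C)B1OC(C)(C)C(C)(C)O1
Why: Miyaura borylation of the alkenyl iodide proceeds with retention of geometry and avoids an alkenyllithium that could suffer O-to-C silyl migration.

Step 7
Reactants: 4 diethyl (2E,6S)-6-(tert-butyldimethylsilyloxy)-2,6-dimethylocta-2,7-dien-1-yl phosphate; 9 alkenyl pinacol boronate
Product: 10 (2Z,4S,7S)-7-(tert-butyldimethylsilyloxy)-3,7-dimethyl-4-(prop-1-en-2-yl)-1-(triethylsilyloxy)nona-2,8-diene
Conditions: CuCl (10 mol%), chiral sulfonate-bearing imidazolinium salt (N-heterocyclic carbene precursor, 11 mol%), NaOMe (2 equiv), THF, 22 to 50 °C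
Reagents that add atoms: none
Why: Copper-catalysed enantioselective allylic substitution (SN2') of the allylic phosphate by the methoxide-activated alkenylboronate should join C8 to C9 with transposition to the isopropenyl group (C10=C1), the new C9 centre (4S in 10) being set by the chiral carbene ligand because the C13 centre is too remote to interfere.

Step 8
Reactants: 10 bis-silyl ether
Product: 11 (2Z,4S,7S)-7-(tert-butyldimethylsilyloxy)-3,7-dimethyl-4-(prop-1-en-2-yl)nona-2,8-dien-1-ol
Conditions: PPTS, MeOH, 0 °C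
Reagents that add atoms: none
Why: Acid-catalysed methanolysis removes the primary triethylsilyl ether much faster than the hindered tertiary TBS ether.

Step 9
Reactants: 11 (Z)-allylic alcohol
Product: 12 (3S,6S,7Z)-9-bromo-3-(tert-butyldimethylsilyloxy)-3,7-dimethyl-6-(prop-1-en-2-yl)nona-1,7-diene
Conditions: CBr4, PPh3, 2,6-lutidine, CH2Cl2, −20 °C
Reagents that add atoms: carbon tetrabromide, BrC(Br)(Br)Br
Why: Appel bromination of a primary allylic alcohol under buffered conditions should proceed without allylic transposition or loss of the (Z)-geometry.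

Step 10
Reactants: 13 1,4-bis(trimethylsilyl)buta-1,3-diyne
Product: 15 buta-1,3-diyn-1-yl(trimethyl)silane, via lithium silylbutadiynide 14 (not isolated)
Conditions: MeLi·LiBr (1 equiv), Et2O, rt; then aq. NH4Cl, 0 °C; dried solution exchanged into CH2Cl2 and used at once
Reagents that add atoms: none
Why: Nucleophilic cleavage of one C(sp)–Si bond by methyllithium (mono-protodesilylation) and protonation give the terminal diyne.

Step 11
Reactants: 15 buta-1,3-diyn-1-yl(trimethyl)silane; 12 (Z)-allylic bromide
Product: 17 [(3E,6Z,8S,11S)-11-(tert-butyldimethylsilyloxy)-3,7,11-trimethyl-8-(prop-1-en-2-yl)trideca-3,6,12-trien-1-yn-1-yl]trimethylsilane, via alkenylalane 16 (not isolated)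
Conditions: Me3Al (2 equiv), Cp2ZrCl2 (0.25 equiv), CH2Cl2, 0 °C to rt; then 12, Pd(PPh3)4 (5 mol%), THF, rt
Reagents that add atoms: trimethylaluminium, C[Al](C)C
Why: Zirconium-catalysed syn-carboalumination of the terminal alkyne (methyl to the internal carbon, silyl alkyne untouched) gives the (E)-alkenylalane, and palladium-catalysed Negishi-type coupling at the primary allylic carbon should give the skipped diene with both alkene geometries retained.

Step 12
Reactants: 17 silyl enyne
Product: 18 (3E,6Z,8S,11S)-11-(tert-butyldimethylsilyloxy)-3,7,11-trimethyl-8-(prop-1-en-2-yl)trideca-3,6,12-trien-1-yne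
Conditions: K2CO3, MeOH, rt
Reagents that add atoms: none
Why: Base-catalysed protodesilylation of the alkynylsilane leaves the silyl ether untouched.

Step 13
Reactants: 18 terminal enyne
Product: 19 2-[(1E,3E,6Z,8S,11S)-11-(tert-butyldimethylsilyloxy)-3,7,11-trimethyl-8-(prop-1-en-2-yl)trideca-1,3,6,12-tetraen-1-yl]-4,4,5,5-tetramethyl-1,3,2-dioxaborolane
Conditions: pinacolborane (1.2 equiv), Cp2Zr(H)Cl (10 mol%), Et3N (10 mol%), CH2Cl2, 40 °C
Reagents that add atoms: pinacolborane, [H]B1OC(C)(C)C(C)(C)O1
Why: Zirconium-catalysed syn, anti-Markovnikov hydroboration of the terminal alkyne (hydrozirconation, then transfer to boron) should give the (1E)-dienyl boronate, the hindered alkenes reacting far more slowly.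

Step 14
Reactants: 19 (1E,3E)-dienyl boronate
Product: 20 trans-fused cycloadduct, 13-O-TBS 2-(pinacolatoboryl)-ent-labda-3,7,14-trien-13-ol (boron cis to the C10 methyl; C5, C9, C10 and C13 as in the target)
Conditions: toluene (0.005 M), BHT (cat.), sealed tube, 185 °C
Reagents that add atoms: none
Why: Heat makes the (1E,3E)-boryl diene (C2=C3–C4=C5) and the isopropenyl group (C10=C1) combine in a concerted, suprafacial [4+2] cycloaddition, the closest known type being the thermal intramolecular Diels–Alder reaction of unactivated 1,7,9-decatrienes and of 1-boryl-1,3-dienes. Ring A closes directly as the new cyclohexene (bonds C1–C2 and C5–C10, alkene C3=C4), and ring B closes at the same moment because the tether C6–C7=C8–C9, held cisoid by the (Z)-alkene, already joins C5 to C10. The trans ring fusion (C5–H anti to the C10 methyl) should follow from the transition state with the tether exo and only the small C20 methyl under the diene, whereas the cis-fused mode would push C9 with its side chain and the C8 methyl under the C4 methyl. The facial sense, and with it the absolute configuration at C5 and C10, is controlled by the C9 stereocentre, whose side chain takes the pseudo-equatorial position anti to the forming C5–C10 bond with C9–H pointing at the diene. C2 is set with boron cis to the angular methyl by the E geometry of the diene, which is of no consequence because this centre becomes a ketone. Chemoselectivity rests on geometry, since the C7=C8 and vinyl alkenes cannot reach the diene, and the 3E geometry rules out a 1,5-hydrogen shift.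

Step 15
Reactants: 20 allylic boronate
Product: 21 13-O-TBS ent-labda-3,7,14-triene-2,13-diol (C2–OH cis to the C10 methyl)
Conditions: 30% H2O2, 3 M NaOH, THF, 0 °C
Reagents that add atoms: hydrogen peroxide, OO
Why: Oxidation of the C–B bond (1,2-migration from boron to oxygen with retention) gives the allylic alcohol without allylic transposition.

Step 16
Reactants: 21 allylic alcohol
Product: 22 13-O-TBS ent-13-hydroxylabda-3,7,14-trien-2-one
Conditions: MnO2 (activated, excess), CH2Cl2, rt
Reagents that add atoms: none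
Why: MnO2 oxidises the secondary allylic alcohol selectively to the conjugated enone, which erases the C2 centre.

Step 17
Reactants: 22 enone
Product: 24 13-O-TBS ent-13-hydroxylabda-7,14-dien-2-one, via trimethylsilyl enol ether 23 (not isolated)
Conditions: MeMgBr (3 equiv), CuBr·SMe2 (10 mol%), TMSCl (3 equiv), DMPU, THF, −78 to −30 °C; then 1 M HCl, THF, 0 °C
Reagents that add atoms: methylmagnesium bromide, C[Mg]Br
Why: Copper-catalysed, chlorosilane-accelerated conjugate addition of methyl to the β,β-disubstituted enone should build the C4 gem-dimethyl group (no new stereocentre), and the trapped silyl enol ether is hydrolysed on work-up.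

Step 18
Reactants: 24 silyl-protected ketone
Product: 25 ent-13-hydroxylabda-7,14-dien-2-one
Conditions: Bu4NF, THF, 45 °C
Reagents that add atoms: none
Why: Fluoride cleavage of the tertiary silyl ether is placed before the metal reduction so that the allylic oxygen is present there as a non-reducible alkoxide.

Step 19
Reactants: 25 keto alcohol
Product: 26 (2R,5R,9R,10R,13S)-ent-labda-7,14-diene-2,13-diol (C2–OH equatorial, trans to the C10 methyl)
Conditions: Li, NH3 (l), THF, t-BuOH, −78 °C; then NH4Cl
Reagents that add atoms: none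
Why: Dissolving-metal reduction of the ketone under thermodynamic control should give the equatorial C2 alcohol, which avoids the two syn-axial methyls at C4 and C10 that would steer a hydride reagent to the axial epimer; the isolated alkenes are inert.

Step 20
Reactants: 26 diol; 27 3-methylbut-2-enoic acid
Product: 28 target, (2R,5R,9R,10R,13S)-13-hydroxy-ent-labda-7,14-dien-2-yl 3-methylbut-2-enoate
Conditions: DCC, DMAP (cat.), CH2Cl2, 0 °C to rt
Reagents that add atoms: none
Why: Steglich esterification should acylate the unhindered secondary equatorial alcohol and leave the tertiary allylic alcohol free.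

**Compound list**
1 | (S)-(+)-linalool | C=C[C@@](C)(O)CCC=C(C)C | starting material
2 | (S)-linalool tert-butyldimethylsilyl ether | C=C[C@@](C)(O[Si](C)(C)C(C)(C)C)CCC=C(C)C | intermediate
3 | (2E,6S)-6-(tert-butyldimethylsilyloxy)-2,6-dimethylocta-2,7-dien-1-ol | C=C[C@@](C)(O[Si](C)(C)C(C)(C)C)CC/C=C(\C)CO | intermediate
4 | diethyl (2E,6S)-6-(tert-butyldimethylsilyloxy)-2,6-dimethylocta-2,7-dien-1-yl phosphate | C=C[C@@](C)(O[Si](C)(C)C(C)(C)C)CC/C=C(\C)COP(=O)(OCC)OCC | intermediate
5 | but-2-yn-1-ol | CC#CCO | starting material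
6 | sodium 2,2-bis(2-methoxyethoxy)-3-methyl-2,5-dihydro-1,2-oxaluminol-2-uide (alkenylaluminate) | [Na+].CC1=CCO[Al-]1(OCCOC)OCCOC | intermediate
7 | (Z)-3-iodobut-2-en-1-ol | C/C(I)=C/CO | intermediate
8 | (Z)-triethyl[(3-iodobut-2-en-1-yl)oxy]silane | C/C(I)=C/CO[Si](CC)(CC)CC | intermediate
9 | triethyl{[3-(4,4,5,5-tetramethyl-1,3,2-dioxaborolan-2-yl)but-2-en-1-yl]oxy}silane, boron cis to CH2OTES | C/C(B1OC(C)(C)C(C)(C)O1)=C/CO[Si](CC)(CC)CC | intermediate
10 | (2Z,4S,7S)-7-(tert-butyldimethylsilyloxy)-3,7-dimethyl-4-(prop-1-en-2-yl)-1-(triethylsilyloxy)nona-2,8-diene | C=C[C@@](C)(O[Si](C)(C)C(C)(C)C)CC[C@@H](C(C)=C)/C(C)=C\CO[Si](CC)(CC)CC | intermediate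
11 | (2Z,4S,7S)-7-(tert-butyldimethylsilyloxy)-3,7-dimethyl-4-(prop-1-en-2-yl)nona-2,8-dien-1-ol | C=C[C@@](C)(O[Si](C)(C)C(C)(C)C)CC[C@@H](C(C)=C)/C(C)=C\CO | intermediate
12 | (3S,6S,7Z)-9-bromo-3-(tert-butyldimethylsilyloxy)-3,7-dimethyl-6-(prop-1-en-2-yl)nona-1,7-diene | C=C[C@@](C)(O[Si](C)(C)C(C)(C)C)CC[C@@H](C(C)=C)/C(C)=C\CBr | intermediate
13 | 1,4-bis(trimethylsilyl)buta-1,3-diyne | C[Si](C)(C)C#CC#C[Si](C)(C)C | starting material
14 | lithium 4-(trimethylsilyl)buta-1,3-diyn-1-ide | [Li+].[C-]#CC#C[Si](C)(C)C | intermediate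
15 | buta-1,3-diyn-1-yl(trimethyl)silane | C#CC#C[Si](C)(C)C | intermediate
16 | (E)-dimethyl[2-methyl-4-(trimethylsilyl)but-1-en-3-yn-1-yl]alane | C[Al](C)/C=C(\C)C#C[Si](C)(C)C | intermediate
17 | [(3E,6Z,8S,11S)-11-(tert-butyldimethylsilyloxy)-3,7,11-trimethyl-8-(prop-1-en-2-yl)trideca-3,6,12-trien-1-yn-1-yl]trimethylsilane | C=C[C@@](C)(O[Si](C)(C)C(C)(C)C)CC[C@@H](C(C)=C)/C(C)=C\C/C=C(\C)C#C[Si](C)(C)C | intermediate
18 | (3E,6Z,8S,11S)-11-(tert-butyldimethylsilyloxy)-3,7,11-trimethyl-8-(prop-1-en-2-yl)trideca-3,6,12-trien-1-yne | C=C[C@@](C)(O[Si](C)(C)C(C)(C)C)CC[C@@H](C(C)=C)/C(C)=C\C/C=C(\C)C#C | intermediate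
19 | (1E,3E,6Z,8S,11S)-dienyl pinacol boronate (Diels–Alder precursor) | C=C[C@@](C)(O[Si](C)(C)C(C)(C)C)CC[C@@H](C(C)=C)/C(C)=C\C/C=C(\C)/C=C/B1OC(C)(C)C(C)(C)O1 | intermediate
20 | 13-O-TBS 2-(pinacolatoboryl)-ent-labda-3,7,14-trien-13-ol, trans-fused, boron cis to the C10 methyl | C=C[C@@](C)(O[Si](C)(C)C(C)(C)C)CC[C@@H]1C(C)=CC[C@@H]2C(C)=C[C@H](B3OC(C)(C)C(C)(C)O3)C[C@@]12C | intermediate
21 | 13-O-TBS ent-labda-3,7,14-triene-2,13-diol, C2–OH cis to the C10 methyl | C=C[C@@](C)(O[Si](C)(C)C(C)(C)C)CC[C@@H]1C(C)=CC[C@@H]2C(C)=C[C@H](O)C[C@@]12C | intermediate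
22 | 13-O-TBS ent-13-hydroxylabda-3,7,14-trien-2-one | C=C[C@@](C)(O[Si](C)(C)C(C)(C)C)CC[C@@H]1C(C)=CC[C@@H]2C(C)=CC(=O)C[C@@]12C | intermediate
23 | 2-(trimethylsilyloxy)-Δ2 silyl enol ether of 24 | C=C[C@@](C)(O[Si](C)(C)C(C)(C)C)CC[C@@H]1C(C)=CC[C@@H]2C(C)(C)C=C(O[Si](C)(C)C)C[C@@]12C | intermediate
24 | 13-O-TBS ent-13-hydroxylabda-7,14-dien-2-one | C=C[C@@](C)(O[Si](C)(C)C(C)(C)C)CC[C@@H]1C(C)=CC[C@@H]2C(C)(C)CC(=O)C[C@@]12C | intermediate
25 | ent-13-hydroxylabda-7,14-dien-2-one | C=C[C@@](C)(O)CC[C@@H]1C(C)=CC[C@@H]2C(C)(C)CC(=O)C[C@@]12C | intermediate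
26 | (2R,5R,9R,10R,13S)-ent-labda-7,14-diene-2,13-diol | C=C[C@@](C)(O)CC[C@@H]1C(C)=CC[C@@H]2C(C)(C)C[C@@H](O)C[C@@]12C | intermediate
27 | 3-methylbut-2-enoic acid | CC(C)=CC(=O)O | starting material
28 | (2R,5R,9R,10R,13S)-13-hydroxy-ent-labda-7,14-dien-2-yl 3-methylbut-2-enoate | C=C[C@@](C)(O)CC[C@@H]1C(C)=CC[C@@H]2C(C)(C)C[C@@H](OC(=O)C=C(C)C)C[C@@]12C | target

**Step count and risks**

Total step count: 20. Longest linear sequence: 16 steps (from (S)-linalool: steps 1–3, 7–9, 11–20).

Steps most likely to fail: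

Step 14. The cycloaddition onto an unactivated 1,1-disubstituted alkene may be slower than thermal loss or isomerisation of the boryl diene (protodeboronation, boron shifts), and exo/endo discrimination may be poor, giving cis-fused material. The fallback carries the C2 oxygen through the cycloaddition on a heat-stable oxygenated diene instead of introducing it by C–B oxidation. It sets out from 19. Oxidation of the alkenyl boronate (NaBO3·4H2O, THF/H2O, rt) should give the β,γ-unsaturated aldehyde (3E,6Z,8S,11S)-11-(tert-butyldimethylsilyloxy)-3,7,11-trimethyl-8-(prop-1-en-2-yl)trideca-3,6,12-trienal F1. Enol acetylation under equilibrating conditions (Ac2O, Et3N, DMAP, 60 °C) should favour the (1E,3E)-dienyl acetate F2, a diene class that tolerates prolonged heating above 200 °C. Intramolecular Diels–Alder reaction (xylenes, BHT, 200–220 °C) should then give the allylic acetate cycloadduct F3. Methanolysis (K2CO3, MeOH) comes back to the route at 21.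

Step 7. The hindered trisubstituted alkenyl nucleophile may give incomplete γ-selectivity (SN2 against SN2') and weak catalyst control of the facial selectivity at C9. The fallback replaces catalyst-controlled substitution by reagent-controlled epoxidation and stereospecific epoxide opening. It sets out from 3. Sharpless asymmetric epoxidation (Ti(OiPr)4, D-(−)-diethyl tartrate, t-BuOOH, 4 Å sieves, CH2Cl2, −20 °C) should give the (2R,3R)-epoxy alcohol F4. Iodine–magnesium exchange on 8 (i-PrMgCl·LiCl, THF) gives the alkenylmagnesium chloride F5. After deprotonation of the hydroxyl (MeMgBr, 1 equiv), F5 with CuI (10 mol%) should open F4 at the less substituted epoxide carbon (C9) with inversion to give the 1,2-diol F6. Corey–Winter olefination (thiocarbonyldiimidazole, DMAP, toluene, 80 °C to the cyclic thionocarbonate F7; then P(OMe)3, 110 °C) turns the diol into the isopropenyl group and comes back to the route at 10.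

Step 17. The β-carbon (C4) is fully substituted and flanked by the ring fusion, so 1,2-addition, enolisation or no addition may win over conjugate addition. The fallback delivers the methyl carbon intramolecularly as a cyclopropane. It sets out from 21. Hydroxyl-directed Simmons–Smith cyclopropanation (Et2Zn, CH2I2, CH2Cl2, 0 °C), fastest at the allylic alcohol alkene, should give the cyclopropyl carbinol F8. Oxidation (Dess–Martin periodinane, NaHCO3, CH2Cl2) gives the cyclopropyl ketone F9. Lithium–ammonia reduction (Li, NH3/THF, −78 °C, quench with solid NH4Cl) should cleave the exocyclic C3–CH2 cyclopropane bond, the one that overlaps the carbonyl π system, so the methylene becomes the second C4 methyl; protonation of the enolate comes back to the route at 24.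

**Further compounds**
F1 | step 14 | (3E,6Z,8S,11S)-11-(tert-butyldimethylsilyloxy)-3,7,11-trimethyl-8-(prop-1-en-2-yl)trideca-3,6,12-trienal | C=C[C@@](C)(O[Si](C)(C)C(C)(C)C)CC[C@@H](C(C)=C)/C(C)=C\C/C=C(\C)CC=O
F2 | step 14 | (1E,3E,6Z,8S,11S)-11-(tert-butyldimethylsilyloxy)-3,7,11-trimethyl-8-(prop-1-en-2-yl)trideca-1,3,6,12-tetraen-1-yl acetate | C=C[C@@](C)(O[Si](C)(C)C(C)(C)C)CC[C@@H](C(C)=C)/C(C)=C\C/C=C(\C)/C=C/OC(C)=O
F3 | step 14 | 2-O-acetyl derivative of 21 (allylic acetate cycloadduct, acetoxy cis to the C10 methyl) | C=C[C@@](C)(O[Si](C)(C)C(C)(C)C)CC[C@@H]1C(C)=CC[C@@H]2C(C)=C[C@H](OC(C)=O)C[C@@]12C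
F4 | step 7 | {(2R,3R)-3-[(3S)-3-(tert-butyldimethylsilyloxy)-3-methylpent-4-en-1-yl]-2-methyloxiran-2-yl}methanol | C=C[C@@](C)(O[Si](C)(C)C(C)(C)C)CC[C@H]1O[C@]1(C)CO
F5 | step 7 | [4-(triethylsilyloxy)but-2-en-2-yl]magnesium chloride, magnesium cis to CH2OTES | Cl[Mg]/C(C)=C\CO[Si](CC)(CC)CC
F6 | step 7 | 1,2-diol from epoxide opening (C10 hydroxy, C1 hydroxymethyl; C9 as in 10) | C=C[C@@](C)(O[Si](C)(C)C(C)(C)C)CC[C@@H]([C@](C)(O)CO)/C(C)=C\CO[Si](CC)(CC)CC
F7 | step 7 | cyclic thionocarbonate of F6 (4-methyl-1,3-dioxolane-2-thione) | C=C[C@@](C)(O[Si](C)(C)C(C)(C)C)CC[C@@H]([C@@]1(C)COC(=S)O1)/C(C)=C\CO[Si](CC)(CC)CC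
F8 | step 17 | 3,4-methano (cyclopropyl) carbinol from 21, methylene cis to the C2 hydroxyl | C=C[C@@](C)(O[Si](C)(C)C(C)(C)C)CC[C@@H]1C(C)=CC[C@@H]2[C@]3(C)C[C@@H]3[C@H](O)C[C@@]12C
F9 | step 17 | 3,4-methano (cyclopropyl) 2-ketone | C=C[C@@](C)(O[Si](C)(C)C(C)(C)C)CC[C@@H]1C(C)=CC[C@@H]2[C@]3(C)C[C@@H]3C(=O)C[C@@]12C
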